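**Retrosynthetic overview**
1. The target (a heliangolide: 1(10)E-derived epoxide, 4Z alkene) comes from its bis-silyl ether by desilylation, and that from the 1(10)-alkene by epoxidation. The α-methylene lactone is closed last among the C–C bonds: the carbonyl carbon C12 (from CO, carried on O6) is joined to the alkyne carbon C11 by palladium-catalysed cyclocarbonylation.
2. Enabling feature: the trans-vicinal C6 hydroxyl and C7 ethynyl group on the ten-membered carbocycle (array O6–C6–C7–C11≡C13). O8 is already esterified, so only O6 can deliver the CO carbon to C11 in a five-membered ring.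
3. C6–C8 triad: C8 by chirality transfer in an anionic oxy-Cope ring expansion; C7 by chelate-controlled ethynylation of the aldolate; C6 and the O8 methacrylate together by Evans–Tishchenko reduction with methacrolein.
4. Ten-membered ring from a 1-alkenyl-6-isopropenylcyclohex-2-enol (C8–C9 bond by [3,3]; ring alkene becomes 4Z, isopropenyl becomes 1(10)E). That comes from a 4-silyloxy-6-isopropenylcyclohexenone, made from a p-quinone monoketal by asymmetric conjugate addition and CBS reduction.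
5. Ring order: six-membered carbocycle (from the arene) → ten-membered carbocycle (step 10) → γ-lactone (step 14) → oxirane (step 15).

Key step: step 14

Remark: germacrane numbering is used in the prose (ring C1–C10; C11, C12, C13 = lactone α-carbon, carbonyl carbon, methylene carbon; C14 = methyl on C10; C15 = CH2O on C4); TBS = tert-butyldimethylsilyl, PMB = 4-methoxybenzyl; compound 1 and all reagents named are assumed to be purchasable.

Step 1
Reactants: 1 2-(hydroxymethyl)-4-methoxyphenol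
Product: 2 2-(hydroxymethyl)-4,4-dimethoxycyclohexa-2,5-dien-1-one
Conditions: PhI(OAc)2, MeOH, 0 °C
Reagents that add atoms: methanol, CO
Why: Oxidative dearomatisation of a 4-methoxyphenol by the trivalent iodine reagent, with para attack of methanol, should give the p-quinone monoketal (no stereocentre).

Step 2
Reactants: 2 2-(hydroxymethyl)-4,4-dimethoxycyclohexa-2,5-dien-1-one
Product: 3 2-[(TBS-oxy)methyl]-4,4-dimethoxycyclohexa-2,5-dien-1-one
Conditions: TBSCl, imidazole, CH2Cl2, 0 °C
Reagents that add atoms: tert-butyldimethylsilyl chloride, CC(C)(C)[Si](C)(C)Cl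
Why: Standard silylation of the only hydroxyl group.

Step 3
Reactants: 3 2-[(TBS-oxy)methyl]-4,4-dimethoxycyclohexa-2,5-dien-1-one
Product: 4 (5R)-2-[(TBS-oxy)methyl]-4,4-dimethoxy-5-(prop-1-en-2-yl)cyclohex-2-en-1-one
Conditions: [Rh(OH)(cod)]2 (cat.), (R)-BINAP, isopropenyl-Bpin, 1,4-dioxane/H2O, 40 °C
Reagents that add atoms: isopropenylboronic acid pinacol ester, C=C(C)B1OC(C)(C)C(C)(C)O1
Why: Hayashi–Miyaura rhodium-catalysed asymmetric conjugate addition should deliver the alkenyl group to the unsubstituted enone arm (the 2-substituted arm is hindered), and the (R)-ligand should set the new centre as 5R, the sense being taken from the addition to cyclohex-2-enone.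

Step 4
Reactants: 4 (5R)-2-[(TBS-oxy)methyl]-4,4-dimethoxy-5-(prop-1-en-2-yl)cyclohex-2-en-1-one
Product: 5 (1S,5R)-2-[(TBS-oxy)methyl]-4,4-dimethoxy-5-(prop-1-en-2-yl)cyclohex-2-en-1-ol
Conditions: (R)-Me-CBS (cat.), catecholborane, toluene, −78 °C
Reagents that add atoms: none
Why: Corey–Bakshi–Shibata 1,2-reduction with the substituted alkenyl arm as the large group should give the (1S)-alcohol, trans to the isopropenyl group, under reagent control.

Step 5
Reactants: 5 (1S,5R)-2-[(TBS-oxy)methyl]-4,4-dimethoxy-5-(prop-1-en-2-yl)cyclohex-2-en-1-ol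
Product: 6 (1S,5R)-1-(TBS-oxy)-2-[(TBS-oxy)methyl]-4,4-dimethoxy-5-(prop-1-en-2-yl)cyclohex-2-ene
Conditions: TBSOTf, 2,6-lutidine, CH2Cl2, −78 °C
Reagents that add atoms: tert-butyldimethylsilyl triflate, CC(C)(C)[Si](C)(C)OS(=O)(=O)C(F)(F)F
Why: Silylation of the secondary allylic alcohol under buffered conditions that keep the ketal.

Step 6
Reactants: 6 (1S,5R)-1-(TBS-oxy)-2-[(TBS-oxy)methyl]-4,4-dimethoxy-5-(prop-1-en-2-yl)cyclohex-2-ene
Product: 7 (4S,6R)-4-(TBS-oxy)-3-[(TBS-oxy)methyl]-6-(prop-1-en-2-yl)cyclohex-2-en-1-one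
Conditions: PPTS (cat.), acetone/H2O, 23 °C
Reagents that add atoms: water, O
Why: Mild hydrolysis of the allylic dimethyl ketal (through the allyl-stabilised oxocarbenium ion) should unveil the enone without touching the silyl ethers or the α-stereocentre.

Step 7
Reactants: 8 4-methoxybenzyl alcohol
Product: 9 (E)-1,2-dichlorovinyl 4-methoxybenzyl ether
Conditions: KH, THF, 0 °C; trichloroethylene, −50 → 23 °C
Reagents that add atoms: trichloroethylene, ClC=C(Cl)Cl
Why: Addition of the potassium alkoxide to dichloroacetylene generated in situ from trichloroethylene is the established route to (E)-1,2-dichlorovinyl ethers, the precursors of alkynyl ethers.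

Step 8
Reactants: 7 (4S,6R)-4-(TBS-oxy)-3-[(TBS-oxy)methyl]-6-(prop-1-en-2-yl)cyclohex-2-en-1-one; 9 (E)-1,2-dichlorovinyl 4-methoxybenzyl ether
Product: 12 (1R,4S,6R)-4-(TBS-oxy)-3-[(TBS-oxy)methyl]-1-[(PMB-oxy)ethynyl]-6-(prop-1-en-2-yl)cyclohex-2-en-1-ol, via chloroethynyl PMB ether 10 (not isolated), via lithium alkynyl ether 11 (not isolated)
Conditions: 9, n-BuLi (2.2 equiv), THF, −78 → −40 °C; then 7, −78 °C; H2O
Reagents that add atoms: none
Why: Elimination and Cl–Li exchange convert 9 into the lithium alkynyl ether, whose 1,2-addition to the enone should occur anti to the adjacent isopropenyl group and set the carbinol centre as 1R (acetylide addition to a ketone).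

Step 9
Reactants: 12 (1R,4S,6R)-4-(TBS-oxy)-3-[(TBS-oxy)methyl]-1-[(PMB-oxy)ethynyl]-6-(prop-1-en-2-yl)cyclohex-2-en-1-ol
Product: 13 (1R,4S,6R)-4-(TBS-oxy)-3-[(TBS-oxy)methyl]-1-[(E)-2-(PMB-oxy)ethenyl]-6-(prop-1-en-2-yl)cyclohex-2-en-1-ol
Conditions: LiAlH4, THF, 0 → 23 °C; aq. NaOH work-up
Reagents that add atoms: none
Why: Hydroxyl-directed trans-hydroalumination of the propargylic alcohol followed by protonolysis should give the (E)-enol ether (trans reduction of propargylic alcohols by LiAlH4).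

Step 10
Reactants: 13 (1R,4S,6R)-4-(TBS-oxy)-3-[(TBS-oxy)methyl]-1-[(E)-2-(PMB-oxy)ethenyl]-6-(prop-1-en-2-yl)cyclohex-2-en-1-ol
Product: 16 (2Z,4S,6E,9R)-4-(TBS-oxy)-3-[(TBS-oxy)methyl]-9-(PMB-oxy)-7-methylcyclodeca-2,6-dien-1-one, via potassium alkoxide 14 (not isolated), via potassium enolate 15 (not isolated)
Conditions: KH, 18-crown-6, THF, 0 → 23 °C; then aq. NH4Cl, −78 °C
Reagents that add atoms: none
Why: Anionic oxy-Cope rearrangement ([3,3] ring expansion) through the chair transition state with both ring bonds equatorial should carry the cyclohexene double bond over as the 4Z alkene, turn the isopropenyl group into the 1(10)E alkene, and relay the configuration of the isopropenyl-bearing carbon through the equatorial (E)-alkoxy terminus to C8 (9R in the product numbering).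

Step 11
Reactants: 16 (2Z,4S,6E,9R)-4-(TBS-oxy)-3-[(TBS-oxy)methyl]-9-(PMB-oxy)-7-methylcyclodeca-2,6-dien-1-one
Product: 17 (2Z,4S,6E,9R)-4-(TBS-oxy)-3-[(TBS-oxy)methyl]-9-hydroxy-7-methylcyclodeca-2,6-dien-1-one
Conditions: DDQ, CH2Cl2/pH 7 buffer, 0 °C
Reagents that add atoms: none
Why: Oxidative cleavage of the PMB ether by DDQ under buffered conditions should leave the silyl ethers, the alkenes and the β-hydroxy ketone intact.

Step 12
Reactants: 17 (2Z,4S,6E,9R)-4-(TBS-oxy)-3-[(TBS-oxy)methyl]-9-hydroxy-7-methylcyclodeca-2,6-dien-1-one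
Product: 20 (2Z,4S,6E,9R,10R)-4-(TBS-oxy)-3-[(TBS-oxy)methyl]-10-ethynyl-9-hydroxy-7-methylcyclodeca-2,6-dien-1-one, via dilithium aldolate dianion 18 (not isolated), via silylalkyne 19 (not isolated)
Conditions: LDA (2.2 equiv), THF, −78 °C; TMS-EBX, −78 °C; then AcOH, TBAF, −20 °C
Reagents that add atoms: 1-[(trimethylsilyl)ethynyl]-1,2-benziodoxol-3(1H)-one (TMS-EBX), C[Si](C)(C)C#CI1OC(=O)c2ccccc12
Why: Proposed new method: the lithium-chelated aldolate dianion 18 (O6–Li–O8 bridge, enolate oxygen cis to C8) should attack the β-carbon of the alkynyl trivalent-iodine reagent from the face anti to C9, and the alkylidene carbene so formed should rearrange by 1,2-silyl shift to the silylalkyne, which sets C7 anti to the C8 oxygen (10R) before fluoride removes the alkyne silyl group; the closest known reaction types are the α-alkynylation of ketone enolates with ethynylbenziodoxolones and the anti-selective Fráter–Seebach alkylation of β-hydroxy carbonyl dianions.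

Step 13
Reactants: 20 (2Z,4S,6E,9R,10R)-4-(TBS-oxy)-3-[(TBS-oxy)methyl]-10-ethynyl-9-hydroxy-7-methylcyclodeca-2,6-dien-1-one
Product: 21 (1R,2S,3R,4Z,6S,8E)-6-(TBS-oxy)-5-[(TBS-oxy)methyl]-2-ethynyl-3-hydroxy-9-methylcyclodeca-4,8-dien-1-yl 2-methylprop-2-enoate
Conditions: methacrolein (excess), SmI2 (30 mol %), THF, −10 °C
Reagents that add atoms: methacrolein, C=C(C)C=O
Why: Evans–Tishchenko reduction: the samarium-bound hemiacetal of methacrolein on O8 should deliver hydride intramolecularly to the C6 ketone through a chair transition state, giving the 1,3-anti alcohol at C6 and leaving the target's methacrylate on O8.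

Step 14
Reactants: 21 (1R,2S,3R,4Z,6S,8E)-6-(TBS-oxy)-5-[(TBS-oxy)methyl]-2-ethynyl-3-hydroxy-9-methylcyclodeca-4,8-dien-1-yl 2-methylprop-2-enoate
Product: 22 (3S,6R,7R,8R)-3,15-bis(TBS-oxy)-8-(methacryloyloxy)germacra-1(10)E,4Z,11(13)-trien-12,6-olide
Conditions: PdCl2 (10 mol %), thiourea (10 mol %), CO (3 atm), acetone, 50 °C
Reagents that add atoms: carbon monoxide, [C-]#[O+]
Why: Divalent palladium, CO and the C6 hydroxyl should give an alkoxycarbonylpalladium chloride whose Pd–C(=O)O bond adds syn across the C11≡C13 triple bond, so that the carbonyl carbon C12 bonds to C11 and the lactone closes, after which protonolysis of the vinylpalladium at C13 by the HCl set free earlier releases the exocyclic methylene and returns divalent palladium without any oxidant or reductant. The closest known reaction type is the palladium-catalysed cyclocarbonylation of homopropargylic alcohols such as trans-2-ethynylcycloalkanols to trans-fused α-methylene-γ-butyrolactones. The lactone ring closes in the 5-exo-dig mode by insertion of the alkyne into the palladium–acyl bond. No new stereocentre is formed: the trans ring fusion is fixed by the C6 and C7 configurations set in steps 12 and 13, and the new alkene is a terminal methylene. The step needs carbonylation to win over direct 5-endo oxypalladation of the alkyne by O6, which CO pressure and the thiourea ligand should secure, and it needs O6 to be the only oxygen that reacts, which holds because O8 carries the methacrylate and O3 and O15 are silylated. In one operation it brings in C12, forms the C11–C12 bond, closes the lactone and unveils the α-methylene group from a precursor that carries only an alkyne and a free alcohol.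

Step 15
Reactants: 22 (3S,6R,7R,8R)-3,15-bis(TBS-oxy)-8-(methacryloyloxy)germacra-1(10)E,4Z,11(13)-trien-12,6-olide
Product: 23 (1R,3S,6R,7R,8R,10R)-1,10-epoxy-3,15-bis(TBS-oxy)-8-(methacryloyloxy)germacra-4Z,11(13)-dien-12,6-olide
Conditions: dimethyldioxirane, acetone/CH2Cl2, −20 °C
Reagents that add atoms: dimethyldioxirane, CC1(C)OO1
Why: The neutral electrophilic dioxirane should epoxidise only the electron-rich trisubstituted 1(10) alkene, from its exposed outer face (the (1R,10R) epoxide is expected), and leave the deactivated 4,5-alkene and the two acrylate-type alkenes.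

Step 16
Reactants: 23 (1R,3S,6R,7R,8R,10R)-1,10-epoxy-3,15-bis(TBS-oxy)-8-(methacryloyloxy)germacra-4Z,11(13)-dien-12,6-olide
Product: 24 (1R,3S,6R,7R,8R,10R)-1,10-epoxy-3,15-dihydroxy-8-(methacryloyloxy)germacra-4Z,11(13)-dien-12,6-olide
Conditions: HF·pyridine, pyridine, THF, 0 → 23 °C
Reagents that add atoms: none
Why: Buffered fluoride should cleave both silyl ethers without opening the acid-sensitive epoxide or adding to the α-methylene lactone.

**Compound list**
1 | 2-(hydroxymethyl)-4-methoxyphenol | COc1ccc(O)c(CO)c1 | starting material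
2 | 2-(hydroxymethyl)-4,4-dimethoxycyclohexa-2,5-dien-1-one | COC1(OC)C=CC(=O)C(CO)=C1 | intermediate
3 | 2-[(TBS-oxy)methyl]-4,4-dimethoxycyclohexa-2,5-dien-1-one | COC1(OC)C=CC(=O)C(CO[Si](C)(C)C(C)(C)C)=C1 | intermediate
4 | (5R)-2-[(TBS-oxy)methyl]-4,4-dimethoxy-5-(prop-1-en-2-yl)cyclohex-2-en-1-one | COC1(OC)C=C(CO[Si](C)(C)C(C)(C)C)C(=O)C[C@@H]1C(C)=C | intermediate
5 | (1S,5R)-2-[(TBS-oxy)methyl]-4,4-dimethoxy-5-(prop-1-en-2-yl)cyclohex-2-en-1-ol | COC1(OC)C=C(CO[Si](C)(C)C(C)(C)C)[C@@H](O)C[C@@H]1C(C)=C | intermediate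
6 | (1S,5R)-1-(TBS-oxy)-2-[(TBS-oxy)methyl]-4,4-dimethoxy-5-(prop-1-en-2-yl)cyclohex-2-ene | COC1(OC)C=C(CO[Si](C)(C)C(C)(C)C)[C@@H](O[Si](C)(C)C(C)(C)C)C[C@@H]1C(C)=C | intermediate
7 | (4S,6R)-4-(TBS-oxy)-3-[(TBS-oxy)methyl]-6-(prop-1-en-2-yl)cyclohex-2-en-1-one | O=C1C=C(CO[Si](C)(C)C(C)(C)C)[C@@H](O[Si](C)(C)C(C)(C)C)C[C@@H]1C(C)=C | intermediate
8 | 4-methoxybenzyl alcohol | COc1ccc(CO)cc1 | starting material
9 | (E)-1,2-dichlorovinyl 4-methoxybenzyl ether | COc1ccc(CO/C(Cl)=C\Cl)cc1 | intermediate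
10 | chloroethynyl 4-methoxybenzyl ether | COc1ccc(COC#CCl)cc1 | intermediate
11 | lithium [(4-methoxybenzyl)oxy]acetylide | COc1ccc(COC#C[Li])cc1 | intermediate
12 | (1R,4S,6R)-4-(TBS-oxy)-3-[(TBS-oxy)methyl]-1-[(PMB-oxy)ethynyl]-6-(prop-1-en-2-yl)cyclohex-2-en-1-ol | O[C@]1(C#COCc2ccc(OC)cc2)C=C(CO[Si](C)(C)C(C)(C)C)[C@@H](O[Si](C)(C)C(C)(C)C)C[C@@H]1C(C)=C | intermediate
13 | (1R,4S,6R)-4-(TBS-oxy)-3-[(TBS-oxy)methyl]-1-[(E)-2-(PMB-oxy)ethenyl]-6-(prop-1-en-2-yl)cyclohex-2-en-1-ol | O[C@]1(/C=C/OCc2ccc(OC)cc2)C=C(CO[Si](C)(C)C(C)(C)C)[C@@H](O[Si](C)(C)C(C)(C)C)C[C@@H]1C(C)=C | intermediate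
14 | potassium alkoxide of 13 | [K+].[O-][C@]1(/C=C/OCc2ccc(OC)cc2)C=C(CO[Si](C)(C)C(C)(C)C)[C@@H](O[Si](C)(C)C(C)(C)C)C[C@@H]1C(C)=C | intermediate
15 | potassium enolate of 16 (C6–C7 enolate, oxygen cis to C8) | [K+].COc1ccc(CO[C@@H]2C/C(C)=C/C[C@H](O[Si](C)(C)C(C)(C)C)/C(CO[Si](C)(C)C(C)(C)C)=C\C([O-])=C\2)cc1 | intermediate
16 | (2Z,4S,6E,9R)-4-(TBS-oxy)-3-[(TBS-oxy)methyl]-9-(PMB-oxy)-7-methylcyclodeca-2,6-dien-1-one | COc1ccc(CO[C@@H]2C/C(C)=C/C[C@H](O[Si](C)(C)C(C)(C)C)/C(CO[Si](C)(C)C(C)(C)C)=C\C(=O)C2)cc1 | intermediate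
17 | (2Z,4S,6E,9R)-4-(TBS-oxy)-3-[(TBS-oxy)methyl]-9-hydroxy-7-methylcyclodeca-2,6-dien-1-one | O[C@@H]1C/C(C)=C/C[C@H](O[Si](C)(C)C(C)(C)C)/C(CO[Si](C)(C)C(C)(C)C)=C\C(=O)C1 | intermediate
18 | dilithium alkoxide-enolate (dianion) of 17 | [Li+].[Li+].[O-][C@@H]1C/C(C)=C/C[C@H](O[Si](C)(C)C(C)(C)C)/C(CO[Si](C)(C)C(C)(C)C)=C\C([O-])=C\1 | intermediate
19 | (2Z,4S,6E,9R,10R)-4-(TBS-oxy)-3-[(TBS-oxy)methyl]-9-hydroxy-7-methyl-10-[(trimethylsilyl)ethynyl]cyclodeca-2,6-dien-1-one | O[C@@H]1C/C(C)=C/C[C@H](O[Si](C)(C)C(C)(C)C)/C(CO[Si](C)(C)C(C)(C)C)=C\C(=O)[C@@H]1C#C[Si](C)(C)C | intermediate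
20 | (2Z,4S,6E,9R,10R)-4-(TBS-oxy)-3-[(TBS-oxy)methyl]-10-ethynyl-9-hydroxy-7-methylcyclodeca-2,6-dien-1-one | O[C@@H]1C/C(C)=C/C[C@H](O[Si](C)(C)C(C)(C)C)/C(CO[Si](C)(C)C(C)(C)C)=C\C(=O)[C@@H]1C#C | intermediate
21 | (1R,2S,3R,4Z,6S,8E)-6-(TBS-oxy)-5-[(TBS-oxy)methyl]-2-ethynyl-3-hydroxy-9-methylcyclodeca-4,8-dien-1-yl 2-methylprop-2-enoate | C=C(C)C(=O)O[C@@H]1C/C(C)=C/C[C@H](O[Si](C)(C)C(C)(C)C)/C(CO[Si](C)(C)C(C)(C)C)=C\[C@@H](O)[C@@H]1C#C | intermediate
22 | (3S,6R,7R,8R)-3,15-bis(TBS-oxy)-8-(methacryloyloxy)germacra-1(10)E,4Z,11(13)-trien-12,6-olide | C=C(C)C(=O)O[C@@H]1C/C(C)=C/C[C@H](O[Si](C)(C)C(C)(C)C)/C(CO[Si](C)(C)C(C)(C)C)=C\[C@H]2OC(=O)C(=C)[C@@H]21 | intermediate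
23 | (1R,3S,6R,7R,8R,10R)-1,10-epoxy-3,15-bis(TBS-oxy)-8-(methacryloyloxy)germacra-4Z,11(13)-dien-12,6-olide | C=C(C)C(=O)O[C@@H]1C[C@@]2(C)O[C@@H]2C[C@H](O[Si](C)(C)C(C)(C)C)/C(CO[Si](C)(C)C(C)(C)C)=C\[C@H]2OC(=O)C(=C)[C@@H]21 | intermediate
24 | (1R,3S,6R,7R,8R,10R)-1,10-epoxy-3,15-dihydroxy-8-(methacryloyloxy)germacra-4Z,11(13)-dien-12,6-olide | C=C(C)C(=O)O[C@@H]1C[C@@]2(C)O[C@@H]2C[C@H](O)/C(CO)=C\[C@H]2OC(=O)C(=C)[C@@H]21 | target

**Step count and risks**
Total step count: 16. Longest linear sequence: 15 steps (steps 1–6 and 8–16; step 7 prepares the side reagent 9).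

Steps most likely to fail:

1. Step 12 (proposed new method). What may go wrong: retro-aldol opening of the ten-membered ring while the aldolate is deprotonated; attack of the electrophile on a non-chelated enolate rotamer with loss of facial control at C7; a second alkynylation; base-induced isomerisation of the α-ethynyl ketone to an allenyl ketone. Fallback (known chemistry): it sets out from 12 and makes the C7–C11 bond by cross-coupling before the ring expansion. Hydroxyl-directed ruthenium-catalysed trans-hydrostannation of 12 (Bu3SnH, [Cp*RuCl]4) should place tin on the carbinol-side alkyne carbon and give the alkenylstannane F1. Iododestannylation (I2) gives the alkenyl iodide F2, and Sonogashira coupling with trimethylsilylacetylene (PdCl2(PPh3)2, CuI, Et3N) gives the enyne carbinol F3. Anionic oxy-Cope rearrangement under the conditions of step 10, followed by kinetic protonation of the enolate at C7, gives the α-alkynyl ketone F4. DDQ as in step 11 then leads to 19, where the route is rejoined (desilylation of the alkyne as in the last part of step 12, then steps 13–16). In this variant C7 is set by protonation and not by alkylation.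

2. Step 10. What may go wrong: β-elimination of the benzyloxide from the enolate after the rearrangement; rearrangement through the alternative chair or a boat, with loss of control over C8 or over the 1(10) alkene geometry; ionisation of the acid-sensitive divinyl carbinol before it rearranges. Fallback: it sets out from 7 and introduces the C8 oxygen only after the ring expansion. 1,2-Addition of vinylmagnesium bromide gives the divinyl carbinol F5, and anionic oxy-Cope rearrangement (KH, 18-crown-6), now without any β-leaving group, gives the cyclodecadienone F6. Dehydrogenation with IBX gives the cross-conjugated trienone F7. Nucleophilic epoxidation of its less substituted enone (t-BuOOH, benzyltrimethylammonium hydroxide) gives the 7,8-epoxy ketone F8, and reductive opening with SmI2 gives the β-hydroxy ketone 17. C8 then rests on peripheral epoxidation and not on chirality transfer.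

3. Step 13. What may go wrong: conjugate addition to, or oligomerisation of, the enal under the samarium catalyst in place of hemiacetal formation and hydride transfer; migration of the acyl group from O8 to O6; epimerisation at C7. Fallback: it sets out from 20 and uses a saturated, masked aldehyde, the usual substrate type for this reduction. Conjugate addition of benzeneselenol to methacrolein gives 2-methyl-3-(phenylselanyl)propanal F9. Evans–Tishchenko reduction of 20 with F9 (SmI2 cat.) gives the C8 3-(phenylselanyl)-2-methylpropanoate F10 with the free C6 alcohol. Oxidation with NaIO4 and selenoxide syn-elimination unveil the methacrylate and give 21.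

Further compounds
F1 | step 12 | C7 alkenylstannane from trans-hydrostannation of 12 (tin on the carbinol-side carbon, PMB-oxy trans to the ring carbon) | O[C@]1(/C(=C/OCc2ccc(OC)cc2)[Sn](CCCC)(CCCC)CCCC)C=C(CO[Si](C)(C)C(C)(C)C)[C@@H](O[Si](C)(C)C(C)(C)C)C[C@@H]1C(C)=C
F2 | step 12 | C7 alkenyl iodide (same geometry as F1) | O[C@]1(/C(I)=C/OCc2ccc(OC)cc2)C=C(CO[Si](C)(C)C(C)(C)C)[C@@H](O[Si](C)(C)C(C)(C)C)C[C@@H]1C(C)=C
F3 | step 12 | enyne carbinol (C7 trimethylsilylethynyl, PMB-oxy trans to the ring carbon) | O[C@]1(/C(C#C[Si](C)(C)C)=C/OCc2ccc(OC)cc2)C=C(CO[Si](C)(C)C(C)(C)C)[C@@H](O[Si](C)(C)C(C)(C)C)C[C@@H]1C(C)=C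
F4 | step 12 | (2Z,4S,6E,9R,10R)-4-(TBS-oxy)-3-[(TBS-oxy)methyl]-9-(PMB-oxy)-7-methyl-10-[(trimethylsilyl)ethynyl]cyclodeca-2,6-dien-1-one | COc1ccc(CO[C@@H]2C/C(C)=C/C[C@H](O[Si](C)(C)C(C)(C)C)/C(CO[Si](C)(C)C(C)(C)C)=C\C(=O)[C@@H]2C#C[Si](C)(C)C)cc1
F5 | step 10 | (1R,4S,6R)-4-(TBS-oxy)-3-[(TBS-oxy)methyl]-1-ethenyl-6-(prop-1-en-2-yl)cyclohex-2-en-1-ol | O[C@]1(C=C)C=C(CO[Si](C)(C)C(C)(C)C)[C@@H](O[Si](C)(C)C(C)(C)C)C[C@@H]1C(C)=C
F6 | step 10 | (2Z,4S,6E)-4-(TBS-oxy)-3-[(TBS-oxy)methyl]-7-methylcyclodeca-2,6-dien-1-one | O=C1CCC/C(C)=C/C[C@H](O[Si](C)(C)C(C)(C)C)/C(CO[Si](C)(C)C(C)(C)C)=C\1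
F7 | step 10 | (2Z,4S,6E,9E)-4-(TBS-oxy)-3-[(TBS-oxy)methyl]-7-methylcyclodeca-2,6,9-trien-1-one | O=C1/C=C/C/C(C)=C/C[C@H](O[Si](C)(C)C(C)(C)C)/C(CO[Si](C)(C)C(C)(C)C)=C\1
F8 | step 10 | trans-7,8-epoxide of F7 (germacrane numbering; C8 oxygen configured as in 17) | O=C1[C@H]2O[C@@H]2C/C(C)=C/C[C@H](O[Si](C)(C)C(C)(C)C)/C(CO[Si](C)(C)C(C)(C)C)=C\1
F9 | step 13 | 2-methyl-3-(phenylselanyl)propanal | CC(C[Se]c1ccccc1)C=O
F10 | step 13 | C8 2-methyl-3-(phenylselanyl)propanoate of the C6 alcohol (analogue of 21, epimers at the ester α-carbon) | CC(C[Se]c1ccccc1)C(=O)O[C@@H]1C/C(C)=C/C[C@H](O[Si](C)(C)C(C)(C)C)/C(CO[Si](C)(C)C(C)(C)C)=C\[C@@H](O)[C@@H]1C#C
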